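Target numbering: ring C1 (carbinol), C2H2, C3HCl, C4(Br)CH3, C5H2, C6H2; side chain C1'H2=C2'–C3'H2–C4'H(OH)–C5'H=C6'(CH3)2.
Cuts, in retrosynthetic order: the C1 O–Si bond; C3'–C4' (2-substituted allylsilane + 3-methylbut-2-enal); C4–Br with C5–H (HBr on a C4=C5 alkene); ring bond C1–C6 (retro Ireland–Claisen to a 6-vinyl-δ-lactone); C3–Cl (epoxy alcohol opening); the C3=C4 alkene of an open-chain ester (cross metathesis).
Enabling feature: C1 carries oxygen and the sp2 carbon C2' (a latent carboxyl carbon) and lies 1,4 across the cyclohexane from the methyl-bearing C4. C1–C6–C5–C4 plus a temporary C4–O–C2'(=O) link is therefore the six-atom array of a [3,3] shift, held by the C2–C3 tether as an oxan-2-one ring.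
Forward order: chain (steps 1–4), epoxide and chlorohydrin (5, 6), temporary lactone ring with its vinyl group (7–9), carbocycle by ring contraction (10), tertiary bromide (11, 12), side chain (13–15).
Stereochemistry: Sharpless epoxidation sets C3/C4 of the chain. Chloride opening with inversion gives the final C3. The sacrificial C4–O centre is relayed to quaternary C1 in the key step, which also merges both C1 epimers. Bromide then adds to C4 anti to chlorine, and C4' comes from a chiral Lewis acid.

Key step: step 10

Assumption: the centre made in step 1 (future C1) is racemic, so compounds 8–12 are carried as pairs of epimers at that carbon, drawn without configuration there, and the pair is merged in step 10.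

Step 1
Reactants: 1 ethyl glyoxylate (ethyl 2-oxoacetate); 2 allylboronic acid pinacol ester (2-allyl-4,4,5,5-tetramethyl-1,3,2-dioxaborolane)
Product: 3 ethyl 2-hydroxypent-4-enoate (racemic)
Conditions: CH2Cl2, 0 °C → rt; H2O work-up
Reagents that add atoms: none
Why: Uncatalysed allylboration of the strongly electrophilic glyoxylate aldehyde through a closed six-membered transition state should give the homoallylic α-hydroxy ester, and the missing stereocontrol is harmless because this centre is made planar again in step 10.

Step 2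
Reactants: 3 ethyl 2-hydroxypent-4-enoate
Product: 4 ethyl 2-[(tert-butyldimethylsilyl)oxy]pent-4-enoate (racemic)
Conditions: TBSCl, imidazole, DMF, rt
Reagents that add atoms: tert-butyldimethylsilyl chloride, CC(C)(C)[Si](C)(C)Cl
Why: Standard silylation of a secondary alcohol installs the one protecting group of the route, which masks the future C1 oxygen against oxidant, base, acid and organometallic reagents until step 15.

Step 3
Reactants: 4 ethyl 2-[(tert-butyldimethylsilyl)oxy]pent-4-enoate; 5 methacrolein (2-methylprop-2-enal)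
Product: 6 ethyl (4E)-2-[(tert-butyldimethylsilyl)oxy]-5-methyl-6-oxohex-4-enoate (racemic)
Conditions: second-generation Hoveyda–Grubbs catalyst (5 mol %), excess 5, CH2Cl2, 40 °C
Reagents that add atoms: none
Why: Olefin cross metathesis of a terminal alkene with an excess of a 1,1-disubstituted enal that hardly homodimerises should give the trisubstituted enal in the thermodynamically preferred E geometry, which later fixes the C3/C4 relative configuration.

Step 4
Reactants: 6 ethyl (4E)-2-[(tert-butyldimethylsilyl)oxy]-5-methyl-6-oxohex-4-enoate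
Product: 7 ethyl (4E)-2-[(tert-butyldimethylsilyl)oxy]-6-hydroxy-5-methylhex-4-enoate (racemic)
Conditions: NaBH4, CeCl3·7H2O, MeOH, 0 °C
Reagents that add atoms: none
Why: Luche reduction delivers hydride 1,2 to the enal only, leaving the ester, the silyl ether and the alkene geometry untouched.

Step 5
Reactants: 7 ethyl (4E)-2-[(tert-butyldimethylsilyl)oxy]-6-hydroxy-5-methylhex-4-enoate
Product: 8 ethyl 2-[(tert-butyldimethylsilyl)oxy]-3-[(2R,3R)-3-(hydroxymethyl)-3-methyloxiran-2-yl]propanoate (both C2 epimers)
Conditions: Ti(OiPr)4 (10 mol %), D-(−)-diisopropyl tartrate (12 mol %), tBuOOH, 4 Å MS, CH2Cl2, −20 °C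
Reagents that add atoms: tert-butyl hydroperoxide, CC(C)(C)OO
Why: Sharpless asymmetric epoxidation of an (E)-2-methyl allylic alcohol, one of its best substrate classes, is reagent controlled, and since L-(+)-tartrate gives (2S,3S)-epoxides from such alcohols the D-(−)-tartrate should give the (2R,3R)-epoxide in both epimers of the remote racemic centre.

Step 6
Reactants: 8 ethyl 2-[(tert-butyldimethylsilyl)oxy]-3-[(2R,3R)-3-(hydroxymethyl)-3-methyloxiran-2-yl]propanoate
Product: 9 ethyl (4S,5R)-2-[(tert-butyldimethylsilyl)oxy]-4-chloro-5,6-dihydroxy-5-methylhexanoate (both C2 epimers)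
Conditions: ClTi(OiPr)3, CH2Cl2, 0 °C → rt; aq. tartaric acid
Reagents that add atoms: chlorotitanium triisopropoxide, CC(C)O[Ti](Cl)(OC(C)C)OC(C)C
Why: Titanium-assisted opening of a 2,3-epoxy alcohol relies on chelation of the epoxy alkoxide, which steers chloride to the distal secondary carbon in an SN2 process faster than the ester carbonyl can take part, so that inversion sets the (S)-chloride (final C3) while the tertiary C–O bond keeps its configuration.

Step 7
Reactants: 9 ethyl (4S,5R)-2-[(tert-butyldimethylsilyl)oxy]-4-chloro-5,6-dihydroxy-5-methylhexanoate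
Product: 10 (5S,6R)-3-[(tert-butyldimethylsilyl)oxy]-5-chloro-6-(hydroxymethyl)-6-methyloxan-2-one (both C3 epimers)
Conditions: PPTS (cat.), 4 Å MS, toluene, 80 °C
Reagents that add atoms: none
Why: Acid-catalysed lactonisation (intramolecular transesterification) should close the six-membered ring through the tertiary hydroxyl rather than a seven-membered ring through the primary one, helped by the gem-dialkyl effect and removal of ethanol, and acid avoids the base-induced closure of the chlorohydrin back to an epoxide.

Step 8
Reactants: 10 (5S,6R)-3-[(tert-butyldimethylsilyl)oxy]-5-chloro-6-(hydroxymethyl)-6-methyloxan-2-one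
Product: 11 (2R,3S)-5-[(tert-butyldimethylsilyl)oxy]-3-chloro-2-methyl-6-oxooxane-2-carbaldehyde (both C5 epimers)
Conditions: Dess–Martin periodinane, CH2Cl2, 0 °C → rt
Reagents that add atoms: none
Why: Dess–Martin oxidation turns the only free (primary, neopentyl-type) alcohol into an aldehyde that has no α-hydrogen and therefore cannot epimerise or eliminate.

Step 9
Reactants: 11 (2R,3S)-5-[(tert-butyldimethylsilyl)oxy]-3-chloro-2-methyl-6-oxooxane-2-carbaldehyde
Product: 12 (5S,6R)-3-[(tert-butyldimethylsilyl)oxy]-5-chloro-6-ethenyl-6-methyloxan-2-one (both C3 epimers)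
Conditions: MePPh3Br, KN(SiMe3)2 (slight deficit), THF, 0 °C; then 11, −78 → 0 °C
Reagents that add atoms: methyltriphenylphosphonium bromide, C[P+](c1ccccc1)(c1ccccc1)c1ccccc1.[Br-]
Why: Wittig methylenation of the aldehyde is much faster at low temperature than attack of the ylide on the lactone carbonyl or on its α-hydrogen, and it completes the allylic ester unit needed for the rearrangement.

Step 10
Reactants: 12 (5S,6R)-3-[(tert-butyldimethylsilyl)oxy]-5-chloro-6-ethenyl-6-methyloxan-2-one
Product: 15 (1R,5S)-1-[(tert-butyldimethylsilyl)oxy]-5-chloro-4-methylcyclohex-3-ene-1-carboxylic acid, via silyl ketene acetal 13 (not isolated), via trimethylsilyl ester 14 (not isolated)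
Conditions: LiN(SiMe3)2, Me3SiCl/Et3N (premixed), THF, −78 °C → rt; exchange THF for toluene, 100 °C; aq. citric acid, THF, rt
Reagents that add atoms: chlorotrimethylsilane, C[Si](C)(C)Cl (its silyl group is present in 13 and 14 only)
Why: Either C1 epimer of 12 is deprotonated and O-silylated to the same cyclic silyl ketene acetal 13, in which C1=C2'(OSiMe3)–O–C4–C5=C6 is an allyl vinyl ether, and on heating a concerted suprafacial [3,3] shift makes C1–C6, breaks C4–O and leaves the alkene at C4=C5. The closest known reaction type is the Ireland–Claisen ring contraction of ω-vinyl lactones, itself the ester-enolate version of the thermal rearrangement of 2-vinyl-3,4-dihydro-2H-pyrans to cyclohexenes. The cyclohexene ring is closed by pericyclic ring contraction and not by an exo or endo attack: since the enol double bond lies inside the oxan-2-one ring, the C2–C3 tether enforces a boat-shaped, bicyclo[2.2.2]octane-like transition state with C1 and C4 as bridgeheads. The one new stereocentre, quaternary C1, is controlled by the sacrificial (R)-configured C4, because the vinyl group can reach C1 only on the lactone face that it occupies; the carboxyl carbon therefore ends up cis to the C3 chlorine, which is (1R) beside the untouched (3S) centre. The step needs O- rather than C-silylation and a rearrangement that outruns 1,3-elimination of chloride by the enolate and ionisation of the tertiary allylic C–O bond; in situ trapping at −78 °C, the two donor oxygens on the ketene acetal (which lower the barrier) and the exo, unhindered position of chlorine in the transition state should secure this. Because C1 is planar in 13, the step is also stereoconvergent and funnels the epimer pair carried since step 1 into one configuration.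

Step 11
Reactants: 15 (1R,5S)-1-[(tert-butyldimethylsilyl)oxy]-5-chloro-4-methylcyclohex-3-ene-1-carboxylic acid
Product: 16 methyl (1R,5S)-1-[(tert-butyldimethylsilyl)oxy]-5-chloro-4-methylcyclohex-3-ene-1-carboxylate
Conditions: Me3SiCHN2, toluene/MeOH, 0 °C
Reagents that add atoms: (trimethylsilyl)diazomethane, C[Si](C)(C)C=[N+]=[N-]
Why: O-Methylation of the hindered acid by a diazomethane equivalent runs under neutral conditions at oxygen and not at the crowded carbonyl carbon, so the allylic chloride is exposed to no base, nucleophile or heat.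

Step 12
Reactants: 16 methyl (1R,5S)-1-[(tert-butyldimethylsilyl)oxy]-5-chloro-4-methylcyclohex-3-ene-1-carboxylate
Product: 17 methyl (1R,3S,4S)-4-bromo-1-[(tert-butyldimethylsilyl)oxy]-3-chloro-4-methylcyclohexane-1-carboxylate
Conditions: HBr (anhydrous), BHT (cat.), CH2Cl2, −40 → 0 °C, dark
Reagents that add atoms: hydrogen bromide, Br
Why: In this ionic Markovnikov hydrobromination, the reaction type by which methallyl-type chlorides take up HBr, protonation at C5 gives the tertiary C4 cation whose face syn to the vicinal C3–Cl bond is closed by weak chlorine bridging and dipole repulsion, so bromide should enter anti to chlorine and set (4S), while cold, darkness and the inhibitor suppress the radical-chain anti-Markovnikov path and the hindered silyl ether next to the ester resists the acid.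

Step 13
Reactants: 17 methyl (1R,3S,4S)-4-bromo-1-[(tert-butyldimethylsilyl)oxy]-3-chloro-4-methylcyclohexane-1-carboxylate
Product: 19 {2-[(1R,3S,4S)-4-bromo-1-[(tert-butyldimethylsilyl)oxy]-3-chloro-4-methylcyclohexyl]prop-2-en-1-yl}trimethylsilane, via bis(silylmethyl) carbinol 18 (not isolated)
Conditions: Me3SiCH2MgCl, CeCl3 (anhydrous), THF, −78 °C → rt; aq. NH4Cl; SiO2, CH2Cl2, rt
Reagents that add atoms: (trimethylsilylmethyl)magnesium chloride, C[Si](C)(C)C[Mg]Cl
Why: Double addition of the weakly basic, strongly oxophilic organocerium reagent to the ester followed by acid-promoted Peterson elimination of one β-silyl group from 18 is the standard conversion of an ester into a 2-substituted allylsilane, and the low basicity of the reagent together with the equatorial C–Br bond, deactivated by the neighbouring chlorine, should hold back E2 and SN1 loss of bromide.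

Step 14
Reactants: 19 {2-[(1R,3S,4S)-4-bromo-1-[(tert-butyldimethylsilyl)oxy]-3-chloro-4-methylcyclohexyl]prop-2-en-1-yl}trimethylsilane; 20 3-methylbut-2-enal
Product: 22 (4S)-2-[(1R,3S,4S)-4-bromo-1-[(tert-butyldimethylsilyl)oxy]-3-chloro-4-methylcyclohexyl]-6-methylhepta-1,5-dien-4-ol, via trimethylsilyl ether 21 (not isolated)
Conditions: acyloxyborane made in situ from (2S,3S)-2-O-(2,6-diisopropoxybenzoyl)tartaric acid and BH3·THF (20 mol %), EtCN, −78 °C; aq. citric acid, THF, 0 °C
Reagents that add atoms: none
Why: In this catalytic asymmetric Hosomi–Sakurai allylation, for which 2-substituted allylsilanes are the reactive substrate class and this enal is a known 1,2-acceptor, the chiral acyloxyborane binds the aldehyde and, in the (2S,3S)-tartrate series on the accepted facial model, leaves its Si face open to the terminal CH2 of 19 in an open transition state, which sets (4'S) under catalyst control because the resident stereocentres are remote, and silyl transfer gives 21, which mild acid cleaves.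

Step 15
Reactants: 22 (4S)-2-[(1R,3S,4S)-4-bromo-1-[(tert-butyldimethylsilyl)oxy]-3-chloro-4-methylcyclohexyl]-6-methylhepta-1,5-dien-4-ol
Product: 23 (1R,3S,4S)-4-bromo-3-chloro-1-[(4S)-4-hydroxy-6-methylhepta-1,5-dien-2-yl]-4-methylcyclohexan-1-ol (target)
Conditions: HF·pyridine, excess pyridine, THF, 0 °C → rt
Reagents that add atoms: none
Why: Fluoride-driven desilylation of the hindered tertiary silyl ether in a pyridine-buffered medium is neither acidic enough to ionise the allylic alcohols nor basic enough to eliminate the equatorial tertiary bromide, so all four stereocentres should be kept.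

Compound list
1 | ethyl glyoxylate | CCOC(=O)C=O | starting material
2 | allylboronic acid pinacol ester | C=CCB1OC(C)(C)C(C)(C)O1 | starting material
3 | ethyl 2-hydroxypent-4-enoate (racemic) | CCOC(=O)C(O)CC=C | intermediate
4 | ethyl 2-[(tert-butyldimethylsilyl)oxy]pent-4-enoate (racemic) | CCOC(=O)C(CC=C)O[Si](C)(C)C(C)(C)C | intermediate
5 | methacrolein | C=C(C)C=O | starting material
6 | ethyl (4E)-2-[(tert-butyldimethylsilyl)oxy]-5-methyl-6-oxohex-4-enoate | CCOC(=O)C(C/C=C(\C)C=O)O[Si](C)(C)C(C)(C)C | intermediate
7 | ethyl (4E)-2-[(tert-butyldimethylsilyl)oxy]-6-hydroxy-5-methylhex-4-enoate | CCOC(=O)C(C/C=C(\C)CO)O[Si](C)(C)C(C)(C)C | intermediate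
8 | ethyl 2-[(tert-butyldimethylsilyl)oxy]-3-[(2R,3R)-3-(hydroxymethyl)-3-methyloxiran-2-yl]propanoate (C2 epimers) | CCOC(=O)C(C[C@H]1O[C@]1(C)CO)O[Si](C)(C)C(C)(C)C | intermediate
9 | ethyl (4S,5R)-2-[(tert-butyldimethylsilyl)oxy]-4-chloro-5,6-dihydroxy-5-methylhexanoate (C2 epimers) | CCOC(=O)C(C[C@H](Cl)[C@](C)(O)CO)O[Si](C)(C)C(C)(C)C | intermediate
10 | (5S,6R)-3-[(tert-butyldimethylsilyl)oxy]-5-chloro-6-(hydroxymethyl)-6-methyloxan-2-one (C3 epimers) | O=C1O[C@](C)(CO)[C@@H](Cl)CC1O[Si](C)(C)C(C)(C)C | intermediate
11 | (2R,3S)-5-[(tert-butyldimethylsilyl)oxy]-3-chloro-2-methyl-6-oxooxane-2-carbaldehyde (C5 epimers) | O=C1O[C@](C)(C=O)[C@@H](Cl)CC1O[Si](C)(C)C(C)(C)C | intermediate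
12 | (5S,6R)-3-[(tert-butyldimethylsilyl)oxy]-5-chloro-6-ethenyl-6-methyloxan-2-one (C3 epimers) | O=C1O[C@](C)(C=C)[C@@H](Cl)CC1O[Si](C)(C)C(C)(C)C | intermediate
13 | (2R,3S)-5-[(tert-butyldimethylsilyl)oxy]-3-chloro-2-ethenyl-2-methyl-6-[(trimethylsilyl)oxy]-3,4-dihydro-2H-pyran | C=C[C@@]1(C)OC(O[Si](C)(C)C)=C(O[Si](C)(C)C(C)(C)C)C[C@@H]1Cl | intermediate
14 | trimethylsilyl (1R,5S)-1-[(tert-butyldimethylsilyl)oxy]-5-chloro-4-methylcyclohex-3-ene-1-carboxylate | C[Si](C)(C)OC(=O)[C@@]1(O[Si](C)(C)C(C)(C)C)CC=C(C)[C@@H](Cl)C1 | intermediate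
15 | (1R,5S)-1-[(tert-butyldimethylsilyl)oxy]-5-chloro-4-methylcyclohex-3-ene-1-carboxylic acid | OC(=O)[C@@]1(O[Si](C)(C)C(C)(C)C)CC=C(C)[C@@H](Cl)C1 | intermediate
16 | methyl (1R,5S)-1-[(tert-butyldimethylsilyl)oxy]-5-chloro-4-methylcyclohex-3-ene-1-carboxylate | COC(=O)[C@@]1(O[Si](C)(C)C(C)(C)C)CC=C(C)[C@@H](Cl)C1 | intermediate
17 | methyl (1R,3S,4S)-4-bromo-1-[(tert-butyldimethylsilyl)oxy]-3-chloro-4-methylcyclohexane-1-carboxylate | COC(=O)[C@@]1(O[Si](C)(C)C(C)(C)C)CC[C@](C)(Br)[C@@H](Cl)C1 | intermediate
18 | 2-[(1R,3S,4S)-4-bromo-1-[(tert-butyldimethylsilyl)oxy]-3-chloro-4-methylcyclohexyl]-1,3-bis(trimethylsilyl)propan-2-ol | C[Si](C)(C)CC(O)(C[Si](C)(C)C)[C@@]1(O[Si](C)(C)C(C)(C)C)CC[C@](C)(Br)[C@@H](Cl)C1 | intermediate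
19 | {2-[(1R,3S,4S)-4-bromo-1-[(tert-butyldimethylsilyl)oxy]-3-chloro-4-methylcyclohexyl]prop-2-en-1-yl}trimethylsilane | C=C(C[Si](C)(C)C)[C@@]1(O[Si](C)(C)C(C)(C)C)CC[C@](C)(Br)[C@@H](Cl)C1 | intermediate
20 | 3-methylbut-2-enal | CC(C)=CC=O | starting material
21 | trimethylsilyl ether of 22 at the C4' oxygen | C=C(C[C@H](O[Si](C)(C)C)C=C(C)C)[C@@]1(O[Si](C)(C)C(C)(C)C)CC[C@](C)(Br)[C@@H](Cl)C1 | intermediate
22 | (4S)-2-[(1R,3S,4S)-4-bromo-1-[(tert-butyldimethylsilyl)oxy]-3-chloro-4-methylcyclohexyl]-6-methylhepta-1,5-dien-4-ol | C=C(C[C@H](O)C=C(C)C)[C@@]1(O[Si](C)(C)C(C)(C)C)CC[C@](C)(Br)[C@@H](Cl)C1 | intermediate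
23 | (1R,3S,4S)-4-bromo-3-chloro-1-[(4S)-4-hydroxy-6-methylhepta-1,5-dien-2-yl]-4-methylcyclohexan-1-ol | C=C(C[C@H](O)C=C(C)C)[C@@]1(O)CC[C@](C)(Br)[C@@H](Cl)C1 | target

Total step count: 15. Longest linear sequence: 15 (fully linear; 1, 2, 5 and 20 are bought).

Steps most likely to fail

Step 12. The alkene is deactivated by the allylic chlorine. Protonation may therefore be slower than ionisation or allylic transposition of the chloride, capture of the C4 cation by the ester carbonyl, or acid loss of the silyl ether. Bromide may also enter with poor facial selectivity.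
Fallback: leave the cationic manifold for a radical one. Setting out from 16, a cobalt-hydride hydrogen-atom-transfer hydrobromination (Co(acac)2, tBuOOH, Et3SiH, 4-toluenesulfonyl bromide, n-PrOH, rt) would place hydrogen on C5. The tertiary C4 radical would then abstract bromine from the sulfonyl bromide on the face anti to the C3–Cl bond. The fallback comes back to the route at 17 and makes no new compound.

Step 13. The second addition to the neopentyl-type, α-silyloxy carbonyl group may stall. The excess organometallic reagent may also attack the tertiary bromide by elimination or halogen–metal exchange.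
Fallback: make C3'–C4' by an aldol reaction and build the 1,1-disubstituted alkene last, from a ketone. Setting out from 17, the small, non-basic Tebbe reagent Cp2Ti(μ-Cl)(μ-CH2)AlMe2 (toluene/THF/pyridine, −40 °C → rt) would methylenate the ester to the methyl enol ether F1. Aqueous oxalic acid on silica would hydrolyse this to the methyl ketone F2. Enolisation with Ipc2BCl/Et3N (the antipode that attacks the Si face of the aldehyde) and addition of 20 would give the (S)-β-hydroxy ketone F3, and Me3SiCl/imidazole would give its trimethylsilyl ether F4. Petasis methylenation of F4 (Cp2TiMe2, toluene, 65 °C) leads to 21, where the fallback comes back to the route.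

Step 14. The bulky 2-substituent may slow turnover of the mild catalyst. Protodesilylation or an uncatalysed background reaction could then take over, with poor facial selectivity at C4'.
Fallback: separate bond formation from stereocontrol. Setting out from 19 and 20, BF3·OEt2 (CH2Cl2, −78 °C) would give the alcohol as the mixture of C4' epimers F5, and Dess–Martin oxidation would give the enone F6. Corey–Bakshi–Shibata reduction ((R)-2-methyl-CBS-oxazaborolidine, catecholborane, toluene, −78 °C, with the 2-methylprop-1-enyl group as the large substituent) would give the (4'S)-alcohol. This brings the fallback back to the route at 22.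

Further compounds
F0 | step 12 | none | none
F1 | step 13 | tert-butyl{[(1R,3S,4S)-4-bromo-3-chloro-1-(1-methoxyethenyl)-4-methylcyclohexyl]oxy}dimethylsilane | C=C(OC)[C@@]1(O[Si](C)(C)C(C)(C)C)CC[C@](C)(Br)[C@@H](Cl)C1
F2 | step 13 | 1-[(1R,3S,4S)-4-bromo-1-[(tert-butyldimethylsilyl)oxy]-3-chloro-4-methylcyclohexyl]ethan-1-one | CC(=O)[C@@]1(O[Si](C)(C)C(C)(C)C)CC[C@](C)(Br)[C@@H](Cl)C1
F3 | step 13 | (3S)-1-[(1R,3S,4S)-4-bromo-1-[(tert-butyldimethylsilyl)oxy]-3-chloro-4-methylcyclohexyl]-3-hydroxy-5-methylhex-4-en-1-one | O=C(C[C@H](O)C=C(C)C)[C@@]1(O[Si](C)(C)C(C)(C)C)CC[C@](C)(Br)[C@@H](Cl)C1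
F4 | step 13 | (3S)-1-[(1R,3S,4S)-4-bromo-1-[(tert-butyldimethylsilyl)oxy]-3-chloro-4-methylcyclohexyl]-5-methyl-3-[(trimethylsilyl)oxy]hex-4-en-1-one | O=C(C[C@H](O[Si](C)(C)C)C=C(C)C)[C@@]1(O[Si](C)(C)C(C)(C)C)CC[C@](C)(Br)[C@@H](Cl)C1
F5 | step 14 | 2-[(1R,3S,4S)-4-bromo-1-[(tert-butyldimethylsilyl)oxy]-3-chloro-4-methylcyclohexyl]-6-methylhepta-1,5-dien-4-ol (C4 epimers) | C=C(CC(O)C=C(C)C)[C@@]1(O[Si](C)(C)C(C)(C)C)CC[C@](C)(Br)[C@@H](Cl)C1
F6 | step 14 | 2-[(1R,3S,4S)-4-bromo-1-[(tert-butyldimethylsilyl)oxy]-3-chloro-4-methylcyclohexyl]-6-methylhepta-1,5-dien-4-one | C=C(CC(=O)C=C(C)C)[C@@]1(O[Si](C)(C)C(C)(C)C)CC[C@](C)(Br)[C@@H](Cl)C1
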